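The question about this flask is its leftover: target stands still near a third of the starting material charged, and the readings do not tell where the rest of that charge stands.

- birch: starting material 30 mM; second substrate 60 mM; third substrate 60 mM; solid reagent 45 mM; the very flask that is asked about, followed so far
- flask: starting material 30 mM; second substrate 60.0 mM; third substrate 60.0 mM; solid reagent 45.0 mM; time 15 h

- red: at 15 h take out 90 % of the target then present, then wait 8.0 h
- blue: change nothing and wait 8.0 h more
- amber: at 15 h add starting material, 50.0 % of the amount charged, then wait 8.0 h

- solid, in amounts per volume of the solution: solid reagent
- target that was removed still counts
- at the start none of the solid reagent is in solution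
- additions bring no volume worth counting

* target, in percent of the starting material first charged, at 15 h
* the option that brings most further target ("none" if no option brings more than 2 percentage points) (red / blue / amber / none)
* target present, with what was taken out counted in, in percent of the starting material first charged, after blue
* target present, with what was taken out counted in, in percent of the starting material first charged, after amber

birch run (percent of the starting material charged)

| time / min | target / % |
|---|---|
| 50.0 | 5.1 |
| 150 | 17.0 |
| 240 | 26.4 |
| 360 | 34.8 |
| 600 | 34.9 |
| 720 | 35.5 |

(each reading ± 0.3 percentage points)

Read down the readings. Target gains 12 percentage points over the 100 min of the first stretch, then 9.4 points over the 90.0 min of the next, so the climb is close to a straight line. After 360 min it gains 0.7 points in 360 min, against a scatter of 0.3 points.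

Follow one dissolved unit of solid reagent to its fork: with the other paths held, its chance of meeting starting material shrinks as starting material shrinks, so in this reckoning a climb that ends with starting material used up bends before it stops. The readings of this flask show a corner instead. This reckoning therefore takes the solid reagent as the limiting reagent and carries one quantity, the capture, which is target made per solid reagent charged: here 23.5 %, a reading from the plateau.

Capture times the solid charge gives 35.2 % of the starting material at 15 h. With no further supply in this reckoning, red, blue and amber each stay below 2 points, so it commits to "none", with blue and amber both ending at that figure.

The forecast parts from this reckoning at amber. It gives 35.2 %, 35.3 % after blue, 52 % after amber, and picks amber, while warning “if the solid is what ran out, amber gives nothing”.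

The flask gives 34.8 % and none: 34.8 % after blue and 34.8 % after amber.

    starting material + partner → target (k = 0.0115 /M/s)
    second substrate + partner → second product (k = 0.00163 /M/s)
    third substrate + partner → third product (k = 0.00528 /M/s)
    partner → decomposed reagent (k = 5.46 × 10⁻⁴ /s)
    solid reagent ⇌ partner, rate k5*(cs5 - [partner]) while solid is left; crystals form when [partner] > cs5 (solubility = 11.0 mM, k = 2.71 × 10⁻⁴ /s)

At 900 min this flask holds 0 % of its solid reagent, 0 mM of partner and 65 % of its starting material, and amber brings 0 points. A neighbour flask charged with 76 mM of solid reagent takes the same reckoning: the capture of 23.5 % gives 59.4 % of its starting material as target. That neighbour also ends with 0 % of its solid reagent, and it stands at 53.3 %, a capture of 21.0 %, with 46.7 % of its starting material still there.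

(The numbers in the tables were computed from invented constants.)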